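**Retrosynthetic overview**

1. The 8''‑O‑4' side chain is attached last to the free ring B phenol of a tetrahydrofuran core: C7''–H by Felkin–Anh ketone reduction, C7''–aryl by aryllithium/Weinreb amide, C8''–O by Mitsunobu inversion of ethyl (S)‑lactate.
2. Core: C7'–H by hydride reduction of the cyclic oxocarbenium ion of a 2‑aryl hemiketal; C7'–aryl (ring B) by aryllithium addition to a 3,4‑trans‑4,5‑cis γ‑butyrolactone; C8'–CH3 by lactone enolate methylation.
3. Key C–C bond (C7–C8): intermolecular asymmetric carbonyl crotylation (allylation of an aldehyde) joining O‑silylvanillin with a (Z)‑crotylborane; it sets C7 and C8, and the vinyl group becomes C8'/C7'.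
4. Ring order: the three benzene rings are bought; the only ring made is the oxolane, first as the γ‑lactone (steps 3–4), then converted into the tetrahydrofuran (steps 6–7).
5. Protection: ring C and ring A phenols as triisopropylsilyl (TIPS) ethers, removed together at the end; ring B phenol as a benzyl ether, removed alone before the side chain is attached.

Assumption: the target is taken exactly as drawn, i.e. (7S,8R,7'R,8'R) core with a (7''R,8''R) threo side chain; lignan numbering is ring C–C7–C8(CH3)–C8'(CH3)–C7'–ring B and ring A–C7''–C8'' for the side chain.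

**Route**

Step 1
Reactants: 1 vanillin
Product: 2 3-methoxy-4-(triisopropylsilyloxy)benzaldehyde
Conditions: TIPSCl, imidazole, DMF, rt
Reagents that add atoms: triisopropylsilyl chloride (TIPSCl), CC(C)[Si](Cl)(C(C)C)C(C)C
Why: Imidazole-promoted O-silylation of the phenol (silyl ether formation) gives a mask for the ring C phenol that is stable to base and organometallics yet labile to fluoride, and no stereocentre is formed.

Step 2
Reactants: 2 3-methoxy-4-(triisopropylsilyloxy)benzaldehyde; 3 cis-2-butene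
Product: 7 (1S,2R)-1-[3-methoxy-4-(triisopropylsilyloxy)phenyl]-2-methylbut-3-en-1-ol, via (Z)-crotylpotassium 4 (not isolated), via (Z)-crotyldiisopinocampheylborane 5 (not isolated), via homoallyl diisopinocampheylborinate 6 (not isolated)
Conditions: cis-2-butene, KOt-Bu, n-BuLi, THF, −78 → −45 °C; (−)-Ipc2BOMe [from (+)-α-pinene], −78 °C; BF3·OEt2, −78 °C; then 2, −78 °C; NaBO3·4H2O, THF/H2O, rt
Reagents that add atoms: none
Why: Brown asymmetric crotylboration (carbonyl allylation through a closed Zimmerman–Traxler chair) transfers the Z-crotyl geometry into the syn relationship while the (−)-Ipc2B ligands direct the crotyl group to the Si face of the aldehyde, so the C7–C8 bond forms with (7S,8R) configuration (typically dr > 95:5, about 90% ee).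

Step 3
Reactants: 7 (1S,2R)-1-[3-methoxy-4-(triisopropylsilyloxy)phenyl]-2-methylbut-3-en-1-ol
Product: 9 (1S,2R)-1-[3-methoxy-4-(triisopropylsilyloxy)phenyl]-2-methylbutane-1,4-diol, via B-alkyl-9-BBN adduct 8 (not isolated)
Conditions: 9-BBN (2.5 equiv), THF, 0 °C → rt; NaBO3·4H2O, H2O, rt
Reagents that add atoms: sodium perborate tetrahydrate (NaBO3·4H2O, supplies the hydroxyl oxygen), [Na+].[Na+].O[B-]1(O)OO[B-](O)(O)OO1.O.O.O.O.O.O
Why: Anti-Markovnikov hydroboration of the monosubstituted alkene with 9-BBN and mild perborate oxidation (hydroboration–oxidation) gives the primary alcohol without touching the two stereocentres or the aryl silyl ether.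

Step 4
Reactants: 9 (1S,2R)-1-[3-methoxy-4-(triisopropylsilyloxy)phenyl]-2-methylbutane-1,4-diol
Product: 11 (4R,5S)-5-[3-methoxy-4-(triisopropylsilyloxy)phenyl]-4-methyldihydrofuran-2(3H)-one, via lactol 10 (not isolated)
Conditions: TEMPO (2,2,6,6-tetramethylpiperidin-1-oxyl, 0.2 equiv), PhI(OAc)2 (2.5 equiv), CH2Cl2, rt
Reagents that add atoms: none
Why: TEMPO/PhI(OAc)2 oxidises the primary alcohol selectively to the aldehyde, which closes to the lactol and is oxidised on to the γ-lactone (oxidative lactonisation), the benzylic C–O bond being kept so that the syn pair becomes the 4,5-cis lactone.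

Step 5
Reactants: 11 (4R,5S)-5-[3-methoxy-4-(triisopropylsilyloxy)phenyl]-4-methyldihydrofuran-2(3H)-one
Product: 13 (3R,4R,5S)-5-[3-methoxy-4-(triisopropylsilyloxy)phenyl]-3,4-dimethyldihydrofuran-2(3H)-one, via lithium enolate 12 (not isolated)
Conditions: LiN(SiMe3)2 (1.1 equiv), THF, −78 °C; MeI (3 equiv), −78 → −40 °C
Reagents that add atoms: iodomethane (MeI), CI
Why: In this kinetic lactone enolate alkylation MeI attacks the planar enolate from the face opposite the adjacent C4 methyl and the C5 aryl group (both on the other face), which sets C8' as R (3,4-trans).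

Step 6
Reactants: 13 (3R,4R,5S)-5-[3-methoxy-4-(triisopropylsilyloxy)phenyl]-3,4-dimethyldihydrofuran-2(3H)-one; 14 1-(benzyloxy)-4-bromo-2-methoxybenzene
Product: 16 (3R,4R,5S)-2-[4-(benzyloxy)-3-methoxyphenyl]-5-[3-methoxy-4-(triisopropylsilyloxy)phenyl]-3,4-dimethyltetrahydrofuran-2-ol (anomer mixture in equilibrium with the open γ-hydroxy ketone; filtered through Et3N-deactivated silica and used at once), via aryllithium 15 (not isolated)
Conditions: 14, n-BuLi, THF, −78 °C; then 13, −78 °C; sat. aq. NH4Cl at −78 °C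
Reagents that add atoms: none
Why: Bromine–lithium exchange followed by 1,2-addition of the aryllithium to the lactone carbonyl at −78 °C stops at the stable lithium hemiketalate (mono-addition), so the ring B aryl–C7' bond is made without disturbing C8', C8 or C7, and the undefined anomeric carbon is removed in the next step.

Step 7
Reactants: 16 (3R,4R,5S)-2-[4-(benzyloxy)-3-methoxyphenyl]-5-[3-methoxy-4-(triisopropylsilyloxy)phenyl]-3,4-dimethyltetrahydrofuran-2-ol
Product: 18 (2R,3R,4R,5S)-2-[4-(benzyloxy)-3-methoxyphenyl]-5-[3-methoxy-4-(triisopropylsilyloxy)phenyl]-3,4-dimethyltetrahydrofuran, via cyclic oxocarbenium ion 17 (not isolated)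
Conditions: Et3SiH (5 equiv), BF3·OEt2 (2.5 equiv), CH2Cl2, −78 °C; Et3N then sat. aq. NaHCO3 at −78 °C
Reagents that add atoms: none
Why: In this ionic (reductive) deoxygenation of a hemiketal the aryl-stabilised cyclic oxocarbenium ion takes hydride by inside attack on the face syn to the adjacent C8' methyl and anti to the C8 methyl and the C7 aryl, which places the ring B aryl trans to the C8' methyl (C7' = R), while −78 °C and a cold quench prevent Lewis-acid epimerisation of the cis benzylic C7 centre.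

Step 8
Reactants: 18 (2R,3R,4R,5S)-2-[4-(benzyloxy)-3-methoxyphenyl]-5-[3-methoxy-4-(triisopropylsilyloxy)phenyl]-3,4-dimethyltetrahydrofuran
Product: 19 2-methoxy-4-{(2R,3R,4R,5S)-5-[3-methoxy-4-(triisopropylsilyloxy)phenyl]-3,4-dimethyltetrahydrofuran-2-yl}phenol
Conditions: H2 (1 atm), Pd/C (10 wt% Pd), EtOAc, rt, stopped at full conversion
Reagents that add atoms: none
Why: Hydrogenolysis of the benzyl aryl ether under neutral conditions frees only the ring B phenol, because the silyl ether is inert and the benzylic C–O bonds of the tetrahydrofuran are cleaved much more slowly.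

Step 9
Reactants: 19 2-methoxy-4-{(2R,3R,4R,5S)-5-[3-methoxy-4-(triisopropylsilyloxy)phenyl]-3,4-dimethyltetrahydrofuran-2-yl}phenol; 20 ethyl (S)-lactate
Product: 21 ethyl (2R)-2-(2-methoxy-4-{(2R,3R,4R,5S)-5-[3-methoxy-4-(triisopropylsilyloxy)phenyl]-3,4-dimethyltetrahydrofuran-2-yl}phenoxy)propanoate
Conditions: PPh3, DIAD (diisopropyl azodicarboxylate), THF, 0 °C → rt
Reagents that add atoms: none
Why: In this Mitsunobu etherification the phenol displaces the activated secondary alkoxyphosphonium of the lactate by SN2 with clean inversion, so (S)-lactate becomes the (R)-aryloxypropanoate that carries C8''.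

Step 10
Reactants: 21 ethyl (2R)-2-(2-methoxy-4-{(2R,3R,4R,5S)-5-[3-methoxy-4-(triisopropylsilyloxy)phenyl]-3,4-dimethyltetrahydrofuran-2-yl}phenoxy)propanoate
Product: 22 (2R)-N-methoxy-N-methyl-2-(2-methoxy-4-{(2R,3R,4R,5S)-5-[3-methoxy-4-(triisopropylsilyloxy)phenyl]-3,4-dimethyltetrahydrofuran-2-yl}phenoxy)propanamide
Conditions: Me(MeO)NH·HCl, i-PrMgCl, THF, −20 → −10 °C
Reagents that add atoms: N,O-dimethylhydroxylamine hydrochloride, CNOC.Cl
Why: Weinreb amide formation by aminolysis of the ester with the chloromagnesium amide of N,O-dimethylhydroxylamine at low temperature proceeds without enolisation of the α-aryloxy stereocentre.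

Step 11
Reactants: 23 4-bromo-2-methoxyphenol
Product: 24 (4-bromo-2-methoxyphenoxy)triisopropylsilane
Conditions: TIPSCl, imidazole, DMF, rt
Reagents that add atoms: triisopropylsilyl chloride (TIPSCl), CC(C)[Si](Cl)(C(C)C)C(C)C
Why: Imidazole-promoted O-silylation (silyl ether formation) masks the ring A phenol with the same fluoride-labile group as ring C, and no stereocentre is involved.

Step 12
Reactants: 22 (2R)-N-methoxy-N-methyl-2-(2-methoxy-4-{(2R,3R,4R,5S)-5-[3-methoxy-4-(triisopropylsilyloxy)phenyl]-3,4-dimethyltetrahydrofuran-2-yl}phenoxy)propanamide; 24 (4-bromo-2-methoxyphenoxy)triisopropylsilane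
Product: 26 (2R)-1-[3-methoxy-4-(triisopropylsilyloxy)phenyl]-2-(2-methoxy-4-{(2R,3R,4R,5S)-5-[3-methoxy-4-(triisopropylsilyloxy)phenyl]-3,4-dimethyltetrahydrofuran-2-yl}phenoxy)propan-1-one, via aryllithium 25 (not isolated)
Conditions: 24 (2 equiv), n-BuLi, THF, −78 °C; then 22, −78 °C; sat. aq. NH4Cl at −78 °C
Reagents that add atoms: none
Why: In this Weinreb ketone synthesis the aryllithium adds once to give a chelated tetrahedral intermediate that collapses to the ketone only on quench, so there is no over-addition and the (R) α-stereocentre is never exposed to base as a ketone.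

Step 13
Reactants: 26 (2R)-1-[3-methoxy-4-(triisopropylsilyloxy)phenyl]-2-(2-methoxy-4-{(2R,3R,4R,5S)-5-[3-methoxy-4-(triisopropylsilyloxy)phenyl]-3,4-dimethyltetrahydrofuran-2-yl}phenoxy)propan-1-one
Product: 27 (1R,2R)-1-[3-methoxy-4-(triisopropylsilyloxy)phenyl]-2-(2-methoxy-4-{(2R,3R,4R,5S)-5-[3-methoxy-4-(triisopropylsilyloxy)phenyl]-3,4-dimethyltetrahydrofuran-2-yl}phenoxy)propan-1-ol
Conditions: Bu4NBH4, CH2Cl2/MeOH (4:1), −78 → −20 °C; sat. aq. NH4Cl
Reagents that add atoms: none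
Why: In this Felkin–Anh (polar model) reduction with a non-chelating borohydride the aryloxy group lies perpendicular to the carbonyl and anti to the incoming hydride, which passes the small H and gives the syn (threo) alcohol, i.e. C7'' = R next to C8'' = R.

Step 14
Reactants: 27 (1R,2R)-1-[3-methoxy-4-(triisopropylsilyloxy)phenyl]-2-(2-methoxy-4-{(2R,3R,4R,5S)-5-[3-methoxy-4-(triisopropylsilyloxy)phenyl]-3,4-dimethyltetrahydrofuran-2-yl}phenoxy)propan-1-ol
Product: 28 target, 4-{(2S,3R,4R,5R)-5-[4-{[(1R,2R)-1-hydroxy-1-(4-hydroxy-3-methoxyphenyl)propan-2-yl]oxy}-3-methoxyphenyl]-3,4-dimethyltetrahydrofuran-2-yl}-2-methoxyphenol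
Conditions: Bu4NF (2.5 equiv), AcOH (2.5 equiv), THF, 0 °C
Reagents that add atoms: none
Why: Fluoride-mediated desilylation cleaves both aryl silyl ethers under acetic-acid buffering, conditions that leave the benzylic alcohol, the alkyl aryl ether and all six stereocentres untouched.

**Compound list**

1 | vanillin (4-hydroxy-3-methoxybenzaldehyde) | COc1cc(C=O)ccc1O | starting material
2 | 3-methoxy-4-(triisopropylsilyloxy)benzaldehyde | COc1cc(C=O)ccc1O[Si](C(C)C)(C(C)C)C(C)C | intermediate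
3 | cis-2-butene [(Z)-but-2-ene] | C/C=C\C | starting material
4 | (Z)-crotylpotassium [(Z)-but-2-enylpotassium] | C/C=C\C[K] | intermediate
5 | (Z)-crotyldiisopinocampheylborane, (−)-Ipc2B series from (+)-α-pinene | C/C=C\CB([C@@H]1C[C@@H]2C[C@@H](C2(C)C)[C@H]1C)[C@@H]1C[C@@H]2C[C@@H](C2(C)C)[C@H]1C | intermediate
6 | (1S,2R)-1-[3-methoxy-4-(triisopropylsilyloxy)phenyl]-2-methylbut-3-enyl diisopinocampheylborinate | B([C@@H]1C[C@@H]2C[C@@H](C2(C)C)[C@H]1C)([C@@H]1C[C@@H]2C[C@@H](C2(C)C)[C@H]1C)O[C@H](c1ccc(O[Si](C(C)C)(C(C)C)C(C)C)c(OC)c1)[C@H](C)C=C | intermediate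
7 | (1S,2R)-1-[3-methoxy-4-(triisopropylsilyloxy)phenyl]-2-methylbut-3-en-1-ol (syn) | O[C@H](c1ccc(O[Si](C(C)C)(C(C)C)C(C)C)c(OC)c1)[C@H](C)C=C | intermediate
8 | (1S,2R)-4-(9-borabicyclo[3.3.1]nonan-9-yl)-1-[3-methoxy-4-(triisopropylsilyloxy)phenyl]-2-methylbutan-1-ol | O[C@H](c1ccc(O[Si](C(C)C)(C(C)C)C(C)C)c(OC)c1)[C@H](C)CCB1C2CCCC1CCC2 | intermediate
9 | (1S,2R)-1-[3-methoxy-4-(triisopropylsilyloxy)phenyl]-2-methylbutane-1,4-diol | O[C@H](c1ccc(O[Si](C(C)C)(C(C)C)C(C)C)c(OC)c1)[C@H](C)CCO | intermediate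
10 | (4R,5S)-5-[3-methoxy-4-(triisopropylsilyloxy)phenyl]-4-methyltetrahydrofuran-2-ol (lactol, anomer mixture) | O1[C@H](c2ccc(O[Si](C(C)C)(C(C)C)C(C)C)c(OC)c2)[C@H](C)CC1O | intermediate
11 | (4R,5S)-5-[3-methoxy-4-(triisopropylsilyloxy)phenyl]-4-methyldihydrofuran-2(3H)-one (4,5-cis) | O1[C@H](c2ccc(O[Si](C(C)C)(C(C)C)C(C)C)c(OC)c2)[C@H](C)CC1=O | intermediate
12 | lithium (4R,5S)-5-[3-methoxy-4-(triisopropylsilyloxy)phenyl]-4-methyl-4,5-dihydrofuran-2-olate (lithium enolate of 11) | O1[C@H](c2ccc(O[Si](C(C)C)(C(C)C)C(C)C)c(OC)c2)[C@H](C)C=C1O[Li] | intermediate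
13 | (3R,4R,5S)-5-[3-methoxy-4-(triisopropylsilyloxy)phenyl]-3,4-dimethyldihydrofuran-2(3H)-one (3,4-trans, 4,5-cis) | O1[C@H](c2ccc(O[Si](C(C)C)(C(C)C)C(C)C)c(OC)c2)[C@H](C)[C@@H](C)C1=O | intermediate
14 | 1-(benzyloxy)-4-bromo-2-methoxybenzene | COc1cc(Br)ccc1OCc1ccccc1 | starting material
15 | [4-(benzyloxy)-3-methoxyphenyl]lithium | COc1cc([Li])ccc1OCc1ccccc1 | intermediate
16 | (3R,4R,5S)-2-[4-(benzyloxy)-3-methoxyphenyl]-5-[3-methoxy-4-(triisopropylsilyloxy)phenyl]-3,4-dimethyltetrahydrofuran-2-ol (anomer mixture) | OC1(c2ccc(OCc3ccccc3)c(OC)c2)O[C@H](c2ccc(O[Si](C(C)C)(C(C)C)C(C)C)c(OC)c2)[C@H](C)[C@H]1C | intermediate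
17 | (3R,4R,5S)-2-[4-(benzyloxy)-3-methoxyphenyl]-5-[3-methoxy-4-(triisopropylsilyloxy)phenyl]-3,4-dimethyl-4,5-dihydro-3H-furan-1-ium (cyclic oxocarbenium ion) | COc1cc(C2=[O+][C@H](c3ccc(O[Si](C(C)C)(C(C)C)C(C)C)c(OC)c3)[C@H](C)[C@H]2C)ccc1OCc1ccccc1 | intermediate
18 | (2R,3R,4R,5S)-2-[4-(benzyloxy)-3-methoxyphenyl]-5-[3-methoxy-4-(triisopropylsilyloxy)phenyl]-3,4-dimethyltetrahydrofuran | COc1cc([C@@H]2O[C@H](c3ccc(O[Si](C(C)C)(C(C)C)C(C)C)c(OC)c3)[C@H](C)[C@H]2C)ccc1OCc1ccccc1 | intermediate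
19 | 2-methoxy-4-{(2R,3R,4R,5S)-5-[3-methoxy-4-(triisopropylsilyloxy)phenyl]-3,4-dimethyltetrahydrofuran-2-yl}phenol | COc1cc([C@@H]2O[C@H](c3ccc(O[Si](C(C)C)(C(C)C)C(C)C)c(OC)c3)[C@H](C)[C@H]2C)ccc1O | intermediate
20 | ethyl (S)-lactate [ethyl (2S)-2-hydroxypropanoate] | CCOC(=O)[C@H](C)O | starting material
21 | ethyl (2R)-2-(2-methoxy-4-{(2R,3R,4R,5S)-5-[3-methoxy-4-(triisopropylsilyloxy)phenyl]-3,4-dimethyltetrahydrofuran-2-yl}phenoxy)propanoate | CCOC(=O)[C@@H](C)Oc1ccc([C@@H]2O[C@H](c3ccc(O[Si](C(C)C)(C(C)C)C(C)C)c(OC)c3)[C@H](C)[C@H]2C)cc1OC | intermediate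
22 | (2R)-N-methoxy-N-methyl-2-(2-methoxy-4-{(2R,3R,4R,5S)-5-[3-methoxy-4-(triisopropylsilyloxy)phenyl]-3,4-dimethyltetrahydrofuran-2-yl}phenoxy)propanamide | CON(C)C(=O)[C@@H](C)Oc1ccc([C@@H]2O[C@H](c3ccc(O[Si](C(C)C)(C(C)C)C(C)C)c(OC)c3)[C@H](C)[C@H]2C)cc1OC | intermediate
23 | 4-bromo-2-methoxyphenol | COc1cc(Br)ccc1O | starting material
24 | (4-bromo-2-methoxyphenoxy)triisopropylsilane | COc1cc(Br)ccc1O[Si](C(C)C)(C(C)C)C(C)C | intermediate
25 | [3-methoxy-4-(triisopropylsilyloxy)phenyl]lithium | COc1cc([Li])ccc1O[Si](C(C)C)(C(C)C)C(C)C | intermediate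
26 | (2R)-1-[3-methoxy-4-(triisopropylsilyloxy)phenyl]-2-(2-methoxy-4-{(2R,3R,4R,5S)-5-[3-methoxy-4-(triisopropylsilyloxy)phenyl]-3,4-dimethyltetrahydrofuran-2-yl}phenoxy)propan-1-one | COc1cc(C(=O)[C@@H](C)Oc2ccc([C@@H]3O[C@H](c4ccc(O[Si](C(C)C)(C(C)C)C(C)C)c(OC)c4)[C@H](C)[C@H]3C)cc2OC)ccc1O[Si](C(C)C)(C(C)C)C(C)C | intermediate
27 | (1R,2R)-1-[3-methoxy-4-(triisopropylsilyloxy)phenyl]-2-(2-methoxy-4-{(2R,3R,4R,5S)-5-[3-methoxy-4-(triisopropylsilyloxy)phenyl]-3,4-dimethyltetrahydrofuran-2-yl}phenoxy)propan-1-ol (threo) | COc1cc([C@@H](O)[C@@H](C)Oc2ccc([C@@H]3O[C@H](c4ccc(O[Si](C(C)C)(C(C)C)C(C)C)c(OC)c4)[C@H](C)[C@H]3C)cc2OC)ccc1O[Si](C(C)C)(C(C)C)C(C)C | intermediate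
28 | 4-{(2S,3R,4R,5R)-5-[4-{[(1R,2R)-1-hydroxy-1-(4-hydroxy-3-methoxyphenyl)propan-2-yl]oxy}-3-methoxyphenyl]-3,4-dimethyltetrahydrofuran-2-yl}-2-methoxyphenol | COc1cc([C@@H](O)[C@@H](C)Oc2ccc([C@@H]3O[C@H](c4ccc(O)c(OC)c4)[C@H](C)[C@H]3C)cc2OC)ccc1O | target

**Summary**

Total step count: 14. Longest linear sequence: 13 steps (steps 1–10 and 12–14, from vanillin); step 11 is a one-step side branch.

Steps most likely to fail, with fallbacks:

First, step 7. The risks are the facial selectivity at C7' and Lewis-acid epimerisation of the cis benzylic C7 centre, which would lead to the all-trans isomer. The fallback sets out from 16 and comes back at 18 without any oxocarbenium/hydride step. NaBH4 (MeOH/THF, 0 °C) reduces the open hydroxy-ketone form of 16 to (1S,2R,3R,4RS)-4-[4-(benzyloxy)-3-methoxyphenyl]-1-[3-methoxy-4-(triisopropylsilyloxy)phenyl]-2,3-dimethylbutane-1,4-diol F6; the C7' carbinol mixture does not matter. MsCl (1.1 equiv) and Et3N in CH2Cl2 at 0 °C then give the benzylic monomesylate F7, which is not isolated. The benzyloxy-substituted benzylic position should ionise more readily than the silyloxy-substituted one, though this selectivity is an expectation and not a certainty. The C7 hydroxyl closes the ring with retention at C7, and the stereoconvergent SN1 closure places the ring B aryl trans to the C8' methyl, giving 18.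

Second, step 13. The risk is that substrate control gives only a moderate threo:erythro ratio. The fallback sets out from 26 and comes back at 27 by replacing substrate control with catalyst control: Corey–Bakshi–Shibata reduction with (R)-2-methyl-CBS-oxazaborolidine [(3aR)-1-methyl-3,3-diphenyltetrahydro-1H,3H-pyrrolo[1,2-c][1,3,2]oxazaborole, 20 mol%] and BH3·SMe2 in THF at −20 °C. If the aryl group behaves as the large substituent, this catalyst delivers hydride to the same face as the Felkin–Anh pathway (matched pair) and gives the (1R,2R) alcohol 27 directly. This fallback makes no new compound, F0.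

Third, step 2. The reagent is operationally demanding: Z → E leakage of the crotylpotassium lowers dr, and the ee is about 90%, with the minor enantiomer only removed later as a diastereomer after step 9. The fallback sets out from 2 and comes back at 7 through an auxiliary-controlled aldol instead of a crotylboration:
- The dibutylboron Z-enolate of (S)-4-benzyl-3-propanoyloxazolidin-2-one (Bu2BOTf, i-Pr2NEt, CH2Cl2, −78 → 0 °C) adds to 2 to give the Evans syn adduct (S)-4-benzyl-3-{(2S,3S)-3-hydroxy-3-[3-methoxy-4-(triisopropylsilyloxy)phenyl]-2-methylpropanoyl}oxazolidin-2-one F1, purified to a single diastereomer.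
- Et3SiOTf and 2,6-lutidine give the triethylsilyl ether (S)-4-benzyl-3-{(2S,3S)-3-[3-methoxy-4-(triisopropylsilyloxy)phenyl]-2-methyl-3-(triethylsilyloxy)propanoyl}oxazolidin-2-one F2.
- LiBH4 (THF, 1 equiv MeOH, 0 °C) removes the auxiliary to give (2R,3S)-3-[3-methoxy-4-(triisopropylsilyloxy)phenyl]-2-methyl-3-(triethylsilyloxy)propan-1-ol F3.
- Dess–Martin periodinane gives (2S,3S)-3-[3-methoxy-4-(triisopropylsilyloxy)phenyl]-2-methyl-3-(triethylsilyloxy)propanal F4.
- Ph3P=CH2 (from Ph3PCH3Br and KN(SiMe3)2, THF, −78 → 0 °C) gives triethyl{(1S,2R)-1-[3-methoxy-4-(triisopropylsilyloxy)phenyl]-2-methylbut-3-enyloxy}silane F5.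
- Pyridinium p-toluenesulfonate in MeOH removes only the triethylsilyl group (the aryl TIPS ether stays) and returns 7 in enantiopure form.

**Further compounds**

F1 | step 2 | (S)-4-benzyl-3-{(2S,3S)-3-hydroxy-3-[3-methoxy-4-(triisopropylsilyloxy)phenyl]-2-methylpropanoyl}oxazolidin-2-one | O[C@H](c1ccc(O[Si](C(C)C)(C(C)C)C(C)C)c(OC)c1)[C@H](C)C(=O)N1[C@@H](Cc2ccccc2)COC1=O
F2 | step 2 | (S)-4-benzyl-3-{(2S,3S)-3-[3-methoxy-4-(triisopropylsilyloxy)phenyl]-2-methyl-3-(triethylsilyloxy)propanoyl}oxazolidin-2-one | CC[Si](CC)(CC)O[C@H](c1ccc(O[Si](C(C)C)(C(C)C)C(C)C)c(OC)c1)[C@H](C)C(=O)N1[C@@H](Cc2ccccc2)COC1=O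
F3 | step 2 | (2R,3S)-3-[3-methoxy-4-(triisopropylsilyloxy)phenyl]-2-methyl-3-(triethylsilyloxy)propan-1-ol | CC[Si](CC)(CC)O[C@H](c1ccc(O[Si](C(C)C)(C(C)C)C(C)C)c(OC)c1)[C@H](C)CO
F4 | step 2 | (2S,3S)-3-[3-methoxy-4-(triisopropylsilyloxy)phenyl]-2-methyl-3-(triethylsilyloxy)propanal | CC[Si](CC)(CC)O[C@H](c1ccc(O[Si](C(C)C)(C(C)C)C(C)C)c(OC)c1)[C@H](C)C=O
F5 | step 2 | triethyl{(1S,2R)-1-[3-methoxy-4-(triisopropylsilyloxy)phenyl]-2-methylbut-3-enyloxy}silane | CC[Si](CC)(CC)O[C@H](c1ccc(O[Si](C(C)C)(C(C)C)C(C)C)c(OC)c1)[C@H](C)C=C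
F6 | step 7 | (1S,2R,3R,4RS)-4-[4-(benzyloxy)-3-methoxyphenyl]-1-[3-methoxy-4-(triisopropylsilyloxy)phenyl]-2,3-dimethylbutane-1,4-diol | O[C@H](c1ccc(O[Si](C(C)C)(C(C)C)C(C)C)c(OC)c1)[C@H](C)[C@@H](C)C(O)c1ccc(OCc2ccccc2)c(OC)c1
F7 | step 7 | (1RS,2R,3R,4S)-1-[4-(benzyloxy)-3-methoxyphenyl]-4-hydroxy-4-[3-methoxy-4-(triisopropylsilyloxy)phenyl]-2,3-dimethylbutyl methanesulfonate | O[C@H](c1ccc(O[Si](C(C)C)(C(C)C)C(C)C)c(OC)c1)[C@H](C)[C@@H](C)C(OS(C)(=O)=O)c1ccc(OCc2ccccc2)c(OC)c1
F0 | step 13 | none | none
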